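**Plan**

1. Retrosynthetic cuts: the spiro-dihydropyran at O–C11 and C13–C13' (hetero-Diels–Alder retron), giving α-methylene lactone 19 and enal 34; in 19 the C11=C13, C7–C11 and C8–O bonds; then C5–C6 of ring B.
2. Enabling feature: C5 of the eudesmanolide half lies between C4, which carries the exocyclic methylene C15, and C6 of ring B. A ring-A allylsilane (C15–Si, C4=C5) with a vinyl ketone chain on C10 can therefore bond C5 to C6 and leave C4=C15 behind.
3. Forward order: ring A is bought (3-methylcyclohexenone), ring B closes in step 5, the lactone ring in step 7; the cyclohexane of the elemane half comes from (S)-carvone; the pyran ring forms last, when the halves are joined (step 18).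
4. Stereochemistry, eudesmanolide half: C10 by ligand-controlled copper-catalysed conjugate addition; C5 by the key step (cis fusion dictated by C10); C7 and C8 by substrate control; C11 by cycloaddition on the convex lactone face.
5. Stereochemistry, elemane half: the carvone stereocentre (C7') steers the isopropenyl group to C5' and, through it, the vinyl precursor to C10'; C7' is then inverted by equilibration next to an acetyl group.
6. Numbering is biogenetic: unprimed for the eudesmanolide half, primed for the elemane half (C10' quaternary, C5' isopropenyl-bearing, C7' side-chain-bearing).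

Key step: step 5

Assumption: the (R)-configured carbene precursor of step 1 is taken to deliver the (R)-configured quaternary centre; should the sense of induction be the opposite, its enantiomer is used.

**Route**

Step 1
Reactants: 1 3-methylcyclohex-2-en-1-one; 2 but-3-en-1-ylmagnesium bromide
Product: 4 (3R)-3-(but-3-en-1-yl)-3-methylcyclohex-1-en-1-yl trifluoromethanesulfonate, via bromomagnesium enolate 3 (not isolated)
Conditions: Cu(OTf)2 (3 mol%), (R)-3-(1-hydroxy-4-methylpentan-2-yl)-1-mesityl-4,5-dihydroimidazolium hexafluorophosphate (4 mol%), Et2O, 0 °C; then N-(5-chloropyridin-2-yl)bis(trifluoromethanesulfonimide), THF/DMPU, 0 °C to rt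
Reagents that add atoms: N-(5-chloropyridin-2-yl)bis(trifluoromethanesulfonimide) (Comins' reagent), O=S(=O)(N(c1ccc(Cl)cn1)S(=O)(=O)C(F)(F)F)C(F)(F)F
Why: copper–carbene-catalysed asymmetric conjugate addition of a primary Grignard reagent to a β-methyl cyclohexenone should set the quaternary C10 by ligand-controlled face selection, and O-sulfonylation of the regiodefined enolate in the same flask fixes the double bond between C4 and C5.

Step 2
Reactants: 4 (3R)-3-(but-3-en-1-yl)-3-methylcyclohex-1-en-1-yl trifluoromethanesulfonate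
Product: 5 (3R)-3-(2-hydroxybut-3-en-1-yl)-3-methylcyclohex-1-en-1-yl trifluoromethanesulfonate (both carbinol epimers)
Conditions: SeO2 (0.5 equiv), t-BuOOH (3 equiv), CH2Cl2, rt
Reagents that add atoms: selenium dioxide, O=[Se]=O; tert-butyl hydroperoxide, CC(C)(C)OO
Why: selenium dioxide allylic oxidation (ene reaction, then 2,3-sigmatropic shift) should hydroxylate the allylic methylene C8 and leave the alkene at C6=C7, the electron-poor enol triflate being inert; the carbinol configuration is irrelevant because step 4 oxidises it.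

Step 3
Reactants: 5 (3R)-3-(2-hydroxybut-3-en-1-yl)-3-methylcyclohex-1-en-1-yl trifluoromethanesulfonate; 6 (trimethylsilyl)methylmagnesium chloride
Product: 7 1-[(1R)-1-methyl-3-[(trimethylsilyl)methyl]cyclohex-2-en-1-yl]but-3-en-2-ol
Conditions: Pd(PPh3)4 (5 mol%), 6 (2.5 equiv), Et2O/THF, 0 °C to rt
Reagents that add atoms: none
Why: Kumada coupling of an enol triflate with a silylmethyl Grignard reagent is the standard entry to such allylsilanes and keeps the alkene at C4=C5; the first equivalent of 6 only deprotonates the hydroxyl group.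

Step 4
Reactants: 7 1-[(1R)-1-methyl-3-[(trimethylsilyl)methyl]cyclohex-2-en-1-yl]but-3-en-2-ol
Product: 8 1-[(1R)-1-methyl-3-[(trimethylsilyl)methyl]cyclohex-2-en-1-yl]but-3-en-2-one
Conditions: Dess–Martin periodinane, NaHCO3, CH2Cl2, 0 °C
Reagents that add atoms: none
Why: buffered Dess–Martin oxidation of the secondary allylic alcohol should give the vinyl ketone without protodesilylation of the acid-labile allylsilane; the enone is used at once.

Step 5
Reactants: 8 1-[(1R)-1-methyl-3-[(trimethylsilyl)methyl]cyclohex-2-en-1-yl]but-3-en-2-one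
Product: 10 (4aR,8aR)-8a-methyl-5-methylideneoctahydronaphthalen-2(1H)-one (cis-fused), via trichlorotitanium enolate 9 (not isolated)
Conditions: TiCl4 (1.1 equiv), CH2Cl2, −78 °C; aq. NaHCO3
Reagents that add atoms: none
Why: TiCl4 binds the vinyl ketone oxygen and the allylsilane adds through its γ-carbon C5 to the enone β-carbon C6; the β-silyl cation at C4 then loses Me3SiCl to leave the exocyclic C4=C15 alkene, and enolate 9 is protonated on work-up to the C8 ketone. The closest known reaction type is the Lewis-acid-mediated intramolecular Hosomi–Sakurai conjugate addition of cyclohexenylmethylsilanes to tethered vinyl ketones. Ring B closes in a 6-endo-trig mode with respect to the enone, C6 and C7 both becoming ring atoms. The only new stereocentre, C5, is controlled by the quaternary C10: the three-atom tether should reach C5 on the face of ring A that carries it, through a chair-like transition state with the chain pseudo-axial, which puts H5 cis to the C10 methyl group. The step needs conjugate rather than carbonyl addition and γ- rather than α-attack of the allylsilane; the first is secured by the enone bound to tetravalent titanium at low temperature, the second by stabilisation of developing charge at C4 by the C15–Si bond.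

Step 6
Reactants: 10 (4aR,8aR)-8a-methyl-5-methylideneoctahydronaphthalen-2(1H)-one; 11 methyl bromoacetate
Product: 13 methyl 2-[(2R,4aR,8aR)-4a-methyl-8-methylidene-3-oxodecahydronaphthalen-2-yl]acetate, via lithium enolate 12 (not isolated)
Conditions: LiN(i-Pr)2, THF, −78 °C; then 11, DMPU, −78 to −30 °C
Reagents that add atoms: none
Why: kinetic deprotonation should occur at C7 rather than at the neopentyl C9, and SN2 alkylation of the enolate is expected on the convex face of the cis-decalin (axial attack syn to H5), which sets C7 with the acetate chain cis to the angular methyl group.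

Step 7
Reactants: 13 methyl 2-[(2R,4aR,8aR)-4a-methyl-8-methylidene-3-oxodecahydronaphthalen-2-yl]acetate
Product: 15 (3aR,4aR,8aR,9aR)-8a-methyl-5-methylidenedecahydronaphtho[2,3-b]furan-2(3H)-one, via lithium alkoxide 14 (not isolated)
Conditions: LiBH(s-Bu)3, THF, −78 °C to rt; aq. NH4Cl; then PPTS (cat.), PhH, rt
Reagents that add atoms: none
Why: the bulky borohydride should attack the C8 ketone equatorially, away from the axial angular methyl group, giving the axial alkoxide cis to the equatorial C7 chain, which closes onto the methyl ester (acyl substitution) to the cis-fused γ-lactone.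

Step 8
Reactants: 15 (3aR,4aR,8aR,9aR)-8a-methyl-5-methylidenedecahydronaphtho[2,3-b]furan-2(3H)-one
Product: 17 (3S,3aR,4aR,8aR,9aR)-3-[(dimethylamino)methyl]-8a-methyl-5-methylidenedecahydronaphtho[2,3-b]furan-2(3H)-one, via lithium lactone enolate 16 (not isolated)
Conditions: LiN(i-Pr)2, THF, −78 °C; then dimethyl(methylidene)ammonium iodide, −78 °C to rt
Reagents that add atoms: dimethyl(methylidene)ammonium iodide (Eschenmoser's salt), C=[N+](C)C.[I-]
Why: Mannich aminomethylation of the lactone enolate with a preformed iminium salt introduces C13 at C11 from the convex face; the C11 configuration is lost again in step 9.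

Step 9
Reactants: 17 (3S,3aR,4aR,8aR,9aR)-3-[(dimethylamino)methyl]-8a-methyl-5-methylidenedecahydronaphtho[2,3-b]furan-2(3H)-one
Product: 19 (3aR,4aR,8aR,9aR)-8a-methyl-3,5-dimethylidenedecahydronaphtho[2,3-b]furan-2(3H)-one, via ammonium iodide 18 (not isolated)
Conditions: MeI, MeOH, rt; then NaHCO3, CH2Cl2/H2O, rt
Reagents that add atoms: none
Why: quaternisation of the Mannich base and mild-base β-elimination of trimethylamine is the standard route to an α-methylene γ-lactone and should not touch the C4 methylene.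

Step 10
Reactants: 20 (S)-(+)-carvone, (5S)-2-methyl-5-(prop-1-en-2-yl)cyclohex-2-en-1-one
Product: 21 (5S)-5-acetyl-2-methylcyclohex-2-en-1-one
Conditions: O3, CH2Cl2/MeOH, −78 °C (Sudan red end point); Me2S, −78 °C to rt
Reagents that add atoms: ozone, [O-][O+]=O
Why: ozonolysis should cleave the electron-rich isopropenyl alkene much faster than the conjugated one, unmasking an acetyl group that later allows epimerisation of this carbon.

Step 11
Reactants: 21 (5S)-5-acetyl-2-methylcyclohex-2-en-1-one
Product: 22 (5S)-2-methyl-5-(2-methyl-1,3-dioxolan-2-yl)cyclohex-2-en-1-one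
Conditions: Me3SiOCH2CH2OSiMe3, Me3SiOTf (2 mol%), CH2Cl2, −78 to −20 °C
Reagents that add atoms: 1,2-bis(trimethylsilyloxy)ethane, C[Si](C)(C)OCCO[Si](C)(C)C
Why: silyl-triflate-catalysed dioxolane formation is selective for a saturated methyl ketone over the less electrophilic conjugated ketone.

Step 12
Reactants: 22 (5S)-2-methyl-5-(2-methyl-1,3-dioxolan-2-yl)cyclohex-2-en-1-one; 23 prop-1-en-2-ylmagnesium bromide; 24 acetaldehyde
Product: 26 (2S,3R,5S)-2-(1-hydroxyethyl)-2-methyl-5-(2-methyl-1,3-dioxolan-2-yl)-3-(prop-1-en-2-yl)cyclohexan-1-one (both carbinol epimers), via bromomagnesium enolate 25 (not isolated)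
Conditions: 23 (1.5 equiv), CuBr·SMe2 (20 mol%), THF, −78 to −40 °C; then 24 (5 equiv), −78 °C; AcOH quench at −78 °C
Reagents that add atoms: none
Why: copper-catalysed conjugate addition of the alkenyl Grignard reagent should occur axially and anti to the C5 substituent (as with carvone), and aldol addition of the resulting enolate to acetaldehyde anti to the new isopropenyl group leaves the methyl group of the quaternary carbon cis to the isopropenyl group.

Step 13
Reactants: 26 (2S,3R,5S)-2-(1-hydroxyethyl)-2-methyl-5-(2-methyl-1,3-dioxolan-2-yl)-3-(prop-1-en-2-yl)cyclohexan-1-one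
Product: 27 (2R,3R,5S)-2-ethenyl-2-methyl-5-(2-methyl-1,3-dioxolan-2-yl)-3-(prop-1-en-2-yl)cyclohexan-1-one
Conditions: methyl N-(triethylammoniosulfonyl)carbamate (Burgess reagent), PhMe, 70 °C
Reagents that add atoms: none
Why: syn-elimination through the sulfamate ester can only remove a methyl hydrogen, the other neighbour being quaternary, so the hydroxyethyl group should become the vinyl group without base-induced retro-aldol cleavage.

Step 14
Reactants: 27 (2R,3R,5S)-2-ethenyl-2-methyl-5-(2-methyl-1,3-dioxolan-2-yl)-3-(prop-1-en-2-yl)cyclohexan-1-one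
Product: 29 2-[(1R,3R,4R)-4-ethenyl-4-methyl-3-(prop-1-en-2-yl)cyclohexyl]-2-methyl-1,3-dioxolane, via hydrazone 28 (not isolated)
Conditions: N2H4·H2O, KOH, diethylene glycol, 130 °C then 195 °C
Reagents that add atoms: none
Why: Wolff–Kishner reduction removes the ring carbonyl, which has only served to activate C5' and C10', under basic conditions that the dioxolane, the non-isomerisable quaternary vinyl group and the isopropenyl group should survive.

Step 15
Reactants: 29 2-[(1R,3R,4R)-4-ethenyl-4-methyl-3-(prop-1-en-2-yl)cyclohexyl]-2-methyl-1,3-dioxolane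
Product: 31 1-[(1S,3R,4R)-4-ethenyl-4-methyl-3-(prop-1-en-2-yl)cyclohexyl]ethan-1-one, via axial methyl ketone 30 (not isolated)
Conditions: 1 M HCl, THF, rt; then NaOMe, MeOH, rt
Reagents that add atoms: water, O
Why: acetal hydrolysis followed by base-mediated enolisation should equilibrate C7' to the equatorial acetyl epimer, cis to the equatorial isopropenyl group, so the stereocentre inherited from carvone is inverted under thermodynamic control (the minor epimer is recycled).

Step 16
Reactants: 31 1-[(1S,3R,4R)-4-ethenyl-4-methyl-3-(prop-1-en-2-yl)cyclohexyl]ethan-1-one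
Product: 33 1-[(1S,3R,4R)-4-ethenyl-4-methyl-3-(prop-1-en-2-yl)cyclohexyl]ethenyl trifluoromethanesulfonate, via potassium enolate 32 (not isolated)
Conditions: KN(SiMe3)2, THF, −78 °C; then PhNTf2, −78 to 0 °C
Reagents that add atoms: N-phenylbis(trifluoromethanesulfonimide), O=S(=O)(N(c1ccccc1)S(=O)(=O)C(F)(F)F)C(F)(F)F
Why: kinetic deprotonation of the methyl ketone at the methyl group and O-sulfonylation should give the 1,1-disubstituted enol triflate without disturbing the adjacent ring stereocentre.

Step 17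
Reactants: 33 1-[(1S,3R,4R)-4-ethenyl-4-methyl-3-(prop-1-en-2-yl)cyclohexyl]ethenyl trifluoromethanesulfonate
Product: 34 2-[(1S,3R,4R)-4-ethenyl-4-methyl-3-(prop-1-en-2-yl)cyclohexyl]prop-2-enal
Conditions: Pd(PPh3)4 (5 mol%), CO (1 atm), Bu3SnH (slow addition), LiCl, THF, 50 °C
Reagents that add atoms: carbon monoxide, [C-]#[O+]
Why: palladium-catalysed reductive carbonylation (formylation) of a vinyl triflate with carbon monoxide and a tin hydride gives the 2-substituted acrolein directly.

Step 18
Reactants: 19 (3aR,4aR,8aR,9aR)-8a-methyl-3,5-dimethylidenedecahydronaphtho[2,3-b]furan-2(3H)-one; 34 2-[(1S,3R,4R)-4-ethenyl-4-methyl-3-(prop-1-en-2-yl)cyclohexyl]prop-2-enal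
Product: 35 CNP0353330.1, the spiro-dihydropyran with the configuration of the given SMILES
Conditions: 34 (2.5 equiv), BHT (5 mol%), PhMe (2 M), 130 °C, sealed tube
Reagents that add atoms: none
Why: thermal hetero-Diels–Alder reaction of the acrolein-type heterodiene (O=C12'–C11'=C13') with the α-methylene lactone as dienophile should join O to the carbonyl-bearing C11 and C13' to C13, the regiochemistry known from acrolein dimerisation and its additions to methacrylates; approach on the convex face of the cis-fused lactone puts the ring oxygen cis to H7 and so sets the spiro centre C11.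

**Compound list**

1 | 3-methylcyclohex-2-en-1-one | CC1=CC(=O)CCC1 | starting material
2 | but-3-en-1-ylmagnesium bromide (commercial solution, or from 4-bromobut-1-ene and Mg in Et2O) | C=CCC[Mg]Br | starting material
3 | bromomagnesium (3R)-3-(but-3-en-1-yl)-3-methylcyclohex-1-en-1-olate | C=CCC[C@@]1(C)CCCC(O[Mg]Br)=C1 | intermediate
4 | (3R)-3-(but-3-en-1-yl)-3-methylcyclohex-1-en-1-yl trifluoromethanesulfonate | C=CCC[C@@]1(C)CCCC(OS(=O)(=O)C(F)(F)F)=C1 | intermediate
5 | (3R)-3-(2-hydroxybut-3-en-1-yl)-3-methylcyclohex-1-en-1-yl trifluoromethanesulfonate (carbinol epimers) | C=CC(O)C[C@@]1(C)CCCC(OS(=O)(=O)C(F)(F)F)=C1 | intermediate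
6 | (trimethylsilyl)methylmagnesium chloride | C[Si](C)(C)C[Mg]Cl | starting material
7 | 1-[(1R)-1-methyl-3-[(trimethylsilyl)methyl]cyclohex-2-en-1-yl]but-3-en-2-ol | C=CC(O)C[C@@]1(C)CCCC(C[Si](C)(C)C)=C1 | intermediate
8 | 1-[(1R)-1-methyl-3-[(trimethylsilyl)methyl]cyclohex-2-en-1-yl]but-3-en-2-one | C=CC(=O)C[C@@]1(C)CCCC(C[Si](C)(C)C)=C1 | intermediate
9 | trichlorotitanium enolate of 10 (C7=C8) | Cl[Ti](Cl)(Cl)OC1=CC[C@@H]2C(=C)CCC[C@]2(C)C1 | intermediate
10 | (4aR,8aR)-8a-methyl-5-methylideneoctahydronaphthalen-2(1H)-one, cis-fused | O=C1C[C@@]2(C)CCCC(=C)[C@H]2CC1 | intermediate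
11 | methyl bromoacetate | COC(=O)CBr | starting material
12 | lithium enolate of 10 (C7=C8) | [Li]OC1=CC[C@@H]2C(=C)CCC[C@]2(C)C1 | intermediate
13 | methyl 2-[(2R,4aR,8aR)-4a-methyl-8-methylidene-3-oxodecahydronaphthalen-2-yl]acetate | O=C1[C@@H](CC(=O)OC)C[C@@H]2C(=C)CCC[C@]2(C)C1 | intermediate
14 | lithium alkoxide of methyl 2-[(2R,3R,4aR,8aR)-3-hydroxy-4a-methyl-8-methylidenedecahydronaphthalen-2-yl]acetate | [Li]O[C@@H]1C[C@@]2(C)CCCC(=C)[C@H]2C[C@@H]1CC(=O)OC | intermediate
15 | (3aR,4aR,8aR,9aR)-8a-methyl-5-methylidenedecahydronaphtho[2,3-b]furan-2(3H)-one | O=C1O[C@@H]2C[C@@]3(C)CCCC(=C)[C@H]3C[C@@H]2C1 | intermediate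
16 | lithium enolate of 15 | [Li]OC1O[C@@H]2C[C@@]3(C)CCCC(=C)[C@H]3C[C@@H]2C=1 | intermediate
17 | (3S,3aR,4aR,8aR,9aR)-3-[(dimethylamino)methyl]-8a-methyl-5-methylidenedecahydronaphtho[2,3-b]furan-2(3H)-one | O=C1O[C@@H]2C[C@@]3(C)CCCC(=C)[C@H]3C[C@@H]2[C@H]1CN(C)C | intermediate
18 | trimethylammonium iodide of 17 | O=C1O[C@@H]2C[C@@]3(C)CCCC(=C)[C@H]3C[C@@H]2[C@H]1C[N+](C)(C)C.[I-] | intermediate
19 | (3aR,4aR,8aR,9aR)-8a-methyl-3,5-dimethylidenedecahydronaphtho[2,3-b]furan-2(3H)-one | O=C1O[C@@H]2C[C@@]3(C)CCCC(=C)[C@H]3C[C@@H]2C1=C | intermediate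
20 | (S)-(+)-carvone, (5S)-2-methyl-5-(prop-1-en-2-yl)cyclohex-2-en-1-one | CC1=CC[C@@H](CC1=O)C(C)=C | starting material
21 | (5S)-5-acetyl-2-methylcyclohex-2-en-1-one | CC1=CC[C@@H](CC1=O)C(C)=O | intermediate
22 | (5S)-2-methyl-5-(2-methyl-1,3-dioxolan-2-yl)cyclohex-2-en-1-one | CC1=CC[C@@H](CC1=O)C1(C)OCCO1 | intermediate
23 | prop-1-en-2-ylmagnesium bromide | CC(=C)[Mg]Br | starting material
24 | acetaldehyde | CC=O | starting material
25 | bromomagnesium enolate from 22 and 23 | CC1=C(O[Mg]Br)C[C@@H](C2(C)OCCO2)C[C@@H]1C(C)=C | intermediate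
26 | (2S,3R,5S)-2-(1-hydroxyethyl)-2-methyl-5-(2-methyl-1,3-dioxolan-2-yl)-3-(prop-1-en-2-yl)cyclohexan-1-one (carbinol epimers) | CC(O)[C@@]1(C)C(=O)C[C@@H](C2(C)OCCO2)C[C@@H]1C(C)=C | intermediate
27 | (2R,3R,5S)-2-ethenyl-2-methyl-5-(2-methyl-1,3-dioxolan-2-yl)-3-(prop-1-en-2-yl)cyclohexan-1-one | C=C[C@@]1(C)C(=O)C[C@@H](C2(C)OCCO2)C[C@@H]1C(C)=C | intermediate
28 | hydrazone of 27 | C=C[C@@]1(C)C(=NN)C[C@@H](C2(C)OCCO2)C[C@@H]1C(C)=C | intermediate
29 | 2-[(1R,3R,4R)-4-ethenyl-4-methyl-3-(prop-1-en-2-yl)cyclohexyl]-2-methyl-1,3-dioxolane | C=C[C@@]1(C)CC[C@@H](C2(C)OCCO2)C[C@@H]1C(C)=C | intermediate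
30 | 1-[(1R,3R,4R)-4-ethenyl-4-methyl-3-(prop-1-en-2-yl)cyclohexyl]ethan-1-one (axial acetyl) | C=C[C@@]1(C)CC[C@@H](C(C)=O)C[C@@H]1C(C)=C | intermediate
31 | 1-[(1S,3R,4R)-4-ethenyl-4-methyl-3-(prop-1-en-2-yl)cyclohexyl]ethan-1-one (equatorial acetyl) | C=C[C@@]1(C)CC[C@H](C(C)=O)C[C@@H]1C(C)=C | intermediate
32 | potassium enolate of 31 (methyl side) | C=C[C@@]1(C)CC[C@H](C(=C)O[K])C[C@@H]1C(C)=C | intermediate
33 | 1-[(1S,3R,4R)-4-ethenyl-4-methyl-3-(prop-1-en-2-yl)cyclohexyl]ethenyl trifluoromethanesulfonate | C=C[C@@]1(C)CC[C@H](C(=C)OS(=O)(=O)C(F)(F)F)C[C@@H]1C(C)=C | intermediate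
34 | 2-[(1S,3R,4R)-4-ethenyl-4-methyl-3-(prop-1-en-2-yl)cyclohexyl]prop-2-enal | C=C[C@@]1(C)CC[C@H](C(=C)C=O)C[C@@H]1C(C)=C | intermediate
35 | CNP0353330.1: 3,4-dihydro-2H-pyran spiro-fused through its C2 to C11 of the lactone 15 skeleton (11R; ring oxygen cis to H7) and bearing the (1S,3R,4R)-4-ethenyl-4-methyl-3-(prop-1-en-2-yl)cyclohexyl group on its C5 | C=C[C@@]1(C)CC[C@H](C2=CO[C@@]3(CC2)C(=O)O[C@@H]2C[C@@]4(C)CCCC(=C)[C@H]4C[C@@H]23)C[C@@H]1C(=C)C | target

**Count and risks**

Total step count: 18. Longest linear sequence: 10 (steps 1–9, then step 18); the elemane half takes steps 10–17.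

Step 18 is the most likely to fail. The cross-cycloaddition may be outrun by self-dimerisation of the enal or by thermal polymerisation of either partner, and face selectivity at C11 may be incomplete. The fallback sets out from 34 and 19 and returns to the route at 35, replacing the pericyclic union by a stepwise one. Conjugate addition of iodide to 34 (NaI, Me3SiCl, MeCN, −20 °C) and quenching with methanol should give (1R,2R,4S)-1-ethenyl-4-(1-iodo-3,3-dimethoxypropan-2-yl)-1-methyl-2-(prop-1-en-2-yl)cyclohexane F4. Tin-hydride-mediated Giese addition of its primary radical to the methylene of 19 (Bu3SnH, AIBN, PhH, 80 °C) forms the C13–C13' bond and gives the 11-H lactone acetal F5. Deprotonation at C11 (KN(SiMe3)2, THF, −78 °C) and oxidation with 2-(phenylsulfonyl)-3-phenyloxaziridine on the convex face gives the 11-hydroxy lactone acetal F6. Aqueous acetic acid in THF then hydrolyses the acetal, and the tertiary alcohol closes to the spiro lactol F7. Dehydration with MeSO2Cl and Et3N (CH2Cl2, 0 °C to rt) gives 35.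

Step 2 is the second risk. Allylic oxidation of the monosubstituted alkene may stall at low conversion or run on to the enone, and the ring allylic positions may compete. The fallback sets out from 4 and returns at 5. RuHCl(CO)(PPh3)3 in toluene at 80 °C moves the terminal alkene by one position to give (3R)-3-[(2E)-but-2-en-1-yl]-3-methylcyclohex-1-en-1-yl trifluoromethanesulfonate F1. Ozonolysis (O3, CH2Cl2, −78 °C; PPh3), which should spare the electron-poor enol triflate, gives 2-[(1R)-1-methyl-3-(trifluoromethanesulfonyloxy)cyclohex-2-en-1-yl]acetaldehyde F2. Addition of vinylmagnesium bromide (THF, −78 °C) then gives 5.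

Step 12 is the third risk. Trapping of the hindered, fully substituted enolate may be reversed by retro-aldol cleavage on warming or quenching, or be pre-empted by proton transfer, so that the two-carbon unit is lost. The fallback sets out from 22 and returns at 27, skipping 26. After the same copper-catalysed addition of 23, enolate 25 is intercepted by Michael addition to phenyl vinyl sulfoxide (THF/DMPU, −78 to 0 °C) to give (2R,3R,5S)-2-methyl-5-(2-methyl-1,3-dioxolan-2-yl)-2-[2-(phenylsulfinyl)ethyl]-3-(prop-1-en-2-yl)cyclohexan-1-one F3. Sulfoxide syn-elimination (PhMe, CaCO3, 110 °C) then gives 27.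

**Further compounds**

F1 | step 2 | (3R)-3-[(2E)-but-2-en-1-yl]-3-methylcyclohex-1-en-1-yl trifluoromethanesulfonate | C/C=C/C[C@@]1(C)CCCC(OS(=O)(=O)C(F)(F)F)=C1
F2 | step 2 | 2-[(1R)-1-methyl-3-(trifluoromethanesulfonyloxy)cyclohex-2-en-1-yl]acetaldehyde | O=CC[C@@]1(C)CCCC(OS(=O)(=O)C(F)(F)F)=C1
F3 | step 12 | (2R,3R,5S)-2-methyl-5-(2-methyl-1,3-dioxolan-2-yl)-2-[2-(phenylsulfinyl)ethyl]-3-(prop-1-en-2-yl)cyclohexan-1-one (sulfoxide epimers) | O=S(CC[C@@]1(C)C(=O)C[C@@H](C2(C)OCCO2)C[C@@H]1C(C)=C)c1ccccc1
F4 | step 18 | (1R,2R,4S)-1-ethenyl-4-(1-iodo-3,3-dimethoxypropan-2-yl)-1-methyl-2-(prop-1-en-2-yl)cyclohexane (side-chain epimers) | C=C[C@@]1(C)CC[C@H](C(CI)C(OC)OC)C[C@@H]1C(C)=C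
F5 | step 18 | (3aR,4aR,8aR,9aR)-3-{3-[(1S,3R,4R)-4-ethenyl-4-methyl-3-(prop-1-en-2-yl)cyclohexyl]-4,4-dimethoxybutyl}-8a-methyl-5-methylidenedecahydronaphtho[2,3-b]furan-2(3H)-one (epimers at C11 and C11') | C=C[C@@]1(C)CC[C@H](C(CCC2C(=O)O[C@@H]3C[C@@]4(C)CCCC(=C)[C@H]4C[C@H]23)C(OC)OC)C[C@@H]1C(C)=C
F6 | step 18 | (3R,3aS,4aR,8aR,9aR)-3-{3-[(1S,3R,4R)-4-ethenyl-4-methyl-3-(prop-1-en-2-yl)cyclohexyl]-4,4-dimethoxybutyl}-3-hydroxy-8a-methyl-5-methylidenedecahydronaphtho[2,3-b]furan-2(3H)-one (epimers at C11') | C=C[C@@]1(C)CC[C@H](C(CC[C@]2(O)C(=O)O[C@@H]3C[C@@]4(C)CCCC(=C)[C@H]4C[C@H]23)C(OC)OC)C[C@@H]1C(C)=C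
F7 | step 18 | spiro lactol: the 6-hydroxytetrahydropyran analogue of 35 (O–CH(OH)–CH in place of O–CH=C; epimers at the two new carbons) | C=C[C@@]1(C)CC[C@H](C2CC[C@]3(OC2O)C(=O)O[C@@H]2C[C@@]4(C)CCCC(=C)[C@H]4C[C@@H]23)C[C@@H]1C(C)=C
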